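**Remark on the chemistry.** Lignan numbering is used for the target: ring A is the syringyl ring (C1–C6), C7 the ketone carbon, C8 the stereogenic methine, C9 the hydroxymethyl carbon; ring B is the guaiacyl ring (C1′–C6′), O4′ the ether oxygen, C7′–C9′ the 3-hydroxypropyl chain. The SMILES descriptor corresponds to (8R).

## Analysis of the target

The target is an 8-O-4′ neolignan in its 7-oxo form. Ring A (3,5-dimethoxy, free 4-OH) carries the C7 ketone, the C8 methine and the C9 hydroxymethyl group. C8 is joined through O4′ to ring B (3′-OMe), which bears the C7′–C9′ hydroxypropyl chain at C1′. There is no ring to build and only one stereocentre, C8 (R). That centre is α to the aryl ketone, carries an aryloxy group and is β to the C9 hydroxyl, so base epimerises it through the enol, reverses the aldol (loss of C9) or eliminates water to the enone. Further sensitive groups are the oxidisable C4 phenol para to the ketone and two primary alcohols (C9, C9′) that must be told apart from the C7 oxygen. The skeleton is trivial; the difficulty is to install this one labile centre in high enantiopurity and never expose it to base afterwards. The route turns the liability into the asset: with C9 at the ester level, the C8–H bond between the C7 carbonyl, the C9 carbonyl and O4′ racemises freely, which is what a dynamic kinetic resolution needs. The free C4–OH of ring A, para to C7, later allows the C7 carbinol alone to be re-oxidised under neutral conditions.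

## Retrosynthetic reasoning

**11 ⇒ 10.** The C7 ketone is taken back to the C7 carbinol; no skeletal bond is cut. In 11 every basic operation endangers C8, whereas in 10 it is an ordinary ether carbon. The forward step must oxidise one secondary carbinol beside two primary alcohols and a phenol. The para-hydroxyl of ring A makes C7–H uniquely prone to quinone dehydrogenation, so no protecting group is needed and the labile ketone appears last, under neutral conditions.

**10 ⇒ 9.** The O4 benzyl ether of ring A is reinstated. It is needed because the earlier steps use strong base and an electrophilic carbenoid that a free phenol would intercept. It is removed by neutral hydrogenolysis.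

**9 ⇒ 8.** Both primary alcohols (C9 and C9′) are traced back to methyl esters. One hydride step reveals both, so the C9′ hydroxyl never needs protection. The C9 ester is also what makes C8 acidic at the preceding stage.

**8 ⇒ 6 (key).** The C7–H bond is cut, and with it the configurations at C7 and C8. The precursor 6 is racemic at C8 and interconverts through its enol 7, so stereocontrol reduces to a catalyst-controlled ketone reduction on a self-correcting substrate. The forward reaction must racemise C8 faster than it reduces the mismatched enantiomer and must give one relative configuration, because C7 is erased later and only C8 survives.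

**6 ⇒ 4 + 5.** The C8–O4′ bond is cut. This is the most convergent cut, separating ring A with C7–C9 from ring B with its chain. Forward, a rhodium carbenoid derived from 4 inserts into the phenolic O–H of 5. The racemic outcome is irrelevant.

**4 ⇒ 3 ⇒ 2 ⇒ 1.** The diazo group comes from diazo transfer to the active methylene of 3. The C8–C9 bond of 3 comes from a crossed Claisen condensation of methyl ketone 2 with a carbonate. Compound 2 is the benzyl ether of commercial 1.

## Alternatives that were turned down

**Alternative 1:** The textbook disconnection of C8–O4′ and C8–C9 around the intact ketone. Bromoketone A1 (from 2) is displaced by phenol A2 to give aryloxy ketone A3, which is hydroxymethylated at C8 under base to give A4, the O-benzyl ether of the racemic target, then debenzylated. This is the shortest route, but it creates C8 directly in its most labile form, under conditions that also reverse the aldol, epimerise C8 and allow a second hydroxymethylation. An enantioselective variant would have to set a centre whose enantiopurity can only fall afterwards, since there is no second stereocentre through which it could be upgraded. It does not control the one element that makes the problem hard.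

**Alternative 2:** Disconnection of C8–O4′ with the stereocentre bought from the chiral pool, plus C7–C1. Mitsunobu inversion of the protected (S)-glycerate A5 with silyl-protected phenol A6 gives (R)-aryloxy ester A7. Acyl substitution by way of an activated amide with aryllithium A8 then installs the ketone, and three deprotections follow. It was turned down because C8 stays α to an ester, an amide and then a ketone through strongly basic and nucleophilic operations. E1cB loss of the C9 trityloxy group and enolisation compete at each one, and any erosion is invisible and uncorrectable. Three protecting groups and the preparation of A5, A6 and A8 also make it longer than the chosen route.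

**Alternative 3:** The biomimetic disconnection of C8–O4′ by radical cross-coupling of two phenols. One-electron oxidation (Ag2O, or a peroxidase with H2O2) of sinapyl alcohol A9 in the presence of A2 would give quinone methide A10, which water traps at C7 to give diol A11; quinone dehydrogenation would then give racemic 11. It was turned down because the radical of A9 prefers 8–8′ homocoupling, and a phenol without a conjugated side chain such as A2 is a poor cross-partner. C8 is formed in a radical recombination with no enantiocontrol, so A11 arises as four stereoisomers and a resolution would be required. The apparent two-step count is therefore illusory.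

Key step: step 5

## Route

**Assumption:** compound 5 (methyl dihydroferulate) is commercially available, as are the two reagents named in the fallback for step 5.

Step 1
Reactants: 1 1-(4-hydroxy-3,5-dimethoxyphenyl)ethan-1-one (acetosyringone)
Product: 2 1-[4-(benzyloxy)-3,5-dimethoxyphenyl]ethan-1-one
Conditions: BnBr, K2CO3, DMF, 60 °C
Reagents that add atoms: benzyl bromide, BrCc1ccccc1
Why: Williamson ether synthesis on an acidic para-acyl phenol. The benzyl ether survives NaH, the carbenoid, transfer hydrogenation and LiBH4, and is removed later by neutral hydrogenolysis.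

Step 2
Reactants: 2 1-[4-(benzyloxy)-3,5-dimethoxyphenyl]ethan-1-one
Product: 3 methyl 3-[4-(benzyloxy)-3,5-dimethoxyphenyl]-3-oxopropanoate
Conditions: NaH (2.5 equiv), dimethyl carbonate, toluene, 90 °C; then AcOH, H2O
Reagents that add atoms: dimethyl carbonate, COC(=O)OC
Why: Crossed Claisen condensation of the methyl ketone enolate with a carbonate, driven by irreversible deprotonation of the β-keto ester formed. It builds the C8–C9 bond with C9 at the ester level.

Step 3
Reactants: 3 methyl 3-[4-(benzyloxy)-3,5-dimethoxyphenyl]-3-oxopropanoate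
Product: 4 methyl 3-[4-(benzyloxy)-3,5-dimethoxyphenyl]-2-diazo-3-oxopropanoate
Conditions: p-ABSA, Et3N, MeCN, 0 °C to rt
Reagents that add atoms: 4-acetamidobenzenesulfonyl azide (p-ABSA), CC(=O)Nc1ccc(cc1)S(=O)(=O)N=[N+]=[N-]
Why: Regitz diazo transfer to the active methylene of a β-keto ester, a reliable reaction for this substrate class.

Step 4
Reactants: 4 methyl 3-[4-(benzyloxy)-3,5-dimethoxyphenyl]-2-diazo-3-oxopropanoate; 5 methyl 3-(4-hydroxy-3-methoxyphenyl)propanoate
Product: 6 methyl 3-[4-(benzyloxy)-3,5-dimethoxyphenyl]-2-[2-methoxy-4-(3-methoxy-3-oxopropyl)phenoxy]-3-oxopropanoate (racemic)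
Conditions: Rh2(OAc)4 (1 mol %), toluene, 80 °C, slow addition of 4 to 5 (1.2 equiv)
Reagents that add atoms: none
Why: Rhodium-carbenoid O–H insertion: the electrophilic acceptor/acceptor carbenoid is captured by the phenolic oxygen (oxonium ylide, then proton shift) and forms the C8–O4′ bond. The chain ester of 5 is inert, and the racemic outcome is intended because C8 of 6 racemises freely.

Step 5
Reactants: 6 methyl 3-[4-(benzyloxy)-3,5-dimethoxyphenyl]-2-[2-methoxy-4-(3-methoxy-3-oxopropyl)phenoxy]-3-oxopropanoate (racemic)
Product: 8 methyl (2S,3R)-3-[4-(benzyloxy)-3,5-dimethoxyphenyl]-3-hydroxy-2-[2-methoxy-4-(3-methoxy-3-oxopropyl)phenoxy]propanoate, via enol tautomer 7 (not isolated)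
Conditions: RuCl[(S,S)-TsDPEN](p-cymene) (2 mol %), HCO2H/Et3N (5:2), CH2Cl2, 30 °C
Reagents that add atoms: none
Why: Noyori–Ikariya asymmetric transfer hydrogenation run as a dynamic kinetic resolution: the ruthenium hydride, regenerated from formate, delivers hydride and the N–H proton to the C7 carbonyl in a concerted outer-sphere six-membered transition state. The closest known reaction type is the transfer-hydrogenative dynamic kinetic resolution of α-alkoxy-β-keto esters of aryl ketones, which gives syn α-alkoxy-β-hydroxy esters. No ring is closed. C7 is set by the catalyst: the edge-to-face contact between ring A and the η6-cymene ligand exposes one carbonyl face, which with the (S,S)-ligand should give 7R. C8 is set by matching: the enantiomers of 6 interconvert through enol 7, because C8–H is flanked by the ketone, the ester and O4′ and is removed by Et3N much faster than the mismatched enantiomer is reduced, and the enantiomer leading to the syn product is reduced preferentially, which gives 8S. The step needs high syn selectivity and fast racemisation, because C7 is erased in step 8 and any anti isomer formed under catalyst control at C7 would carry the wrong C8; the threefold activation of C8–H and the mild temperature secure this. The sense at C7 is immaterial for the target, so the ligand antipode is chosen simply to deliver 8S. Both esters, the benzyl ether and ring B are inert to these conditions.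

Step 6
Reactants: 8 methyl (2S,3R)-3-[4-(benzyloxy)-3,5-dimethoxyphenyl]-3-hydroxy-2-[2-methoxy-4-(3-methoxy-3-oxopropyl)phenoxy]propanoate
Product: 9 (1R,2R)-1-[4-(benzyloxy)-3,5-dimethoxyphenyl]-2-[4-(3-hydroxypropyl)-2-methoxyphenoxy]propane-1,3-diol
Conditions: LiBH4, THF, 0 °C to rt; then H2O
Reagents that add atoms: none
Why: Chemoselective borohydride reduction of both methyl esters, revealing the C9 and C9′ primary alcohols in one operation. The activated α-aryloxy ester is reduced first, after which C8 is no longer α to a carbonyl and is configurationally secure.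

Step 7
Reactants: 9 (1R,2R)-1-[4-(benzyloxy)-3,5-dimethoxyphenyl]-2-[4-(3-hydroxypropyl)-2-methoxyphenoxy]propane-1,3-diol
Product: 10 (1R,2R)-1-(4-hydroxy-3,5-dimethoxyphenyl)-2-[4-(3-hydroxypropyl)-2-methoxyphenoxy]propane-1,3-diol
Conditions: H2 (1 atm), Pd/C, EtOAc, rt
Reagents that add atoms: none
Why: Hydrogenolysis of the aryl benzyl ether under neutral conditions. The aryl benzyl C–O bond should cleave well before the benzylic C7–OH or the C8–O4′ ether is touched.

Step 8
Reactants: 10 (1R,2R)-1-(4-hydroxy-3,5-dimethoxyphenyl)-2-[4-(3-hydroxypropyl)-2-methoxyphenoxy]propane-1,3-diol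
Product: 11 (2R)-3-hydroxy-1-(4-hydroxy-3,5-dimethoxyphenyl)-2-[4-(3-hydroxypropyl)-2-methoxyphenoxy]propan-1-one (target)
Conditions: DDQ (1.05 equiv), 1,4-dioxane, rt, dark
Reagents that add atoms: none
Why: Quinone dehydrogenation of a para-hydroxybenzyl alcohol: hydride abstraction from C7 is assisted by the free C4–OH of ring A, so this carbinol alone should be oxidised while the two primary alcohols and ring B are left. C8 stays sp3 throughout and the medium is neutral to weakly acidic, so the 8R configuration is retained.

## Compound list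

1 | 1-(4-hydroxy-3,5-dimethoxyphenyl)ethan-1-one (acetosyringone) | CC(=O)c1cc(OC)c(O)c(OC)c1 | starting material
2 | 1-[4-(benzyloxy)-3,5-dimethoxyphenyl]ethan-1-one | CC(=O)c1cc(OC)c(OCc2ccccc2)c(OC)c1 | intermediate
3 | methyl 3-[4-(benzyloxy)-3,5-dimethoxyphenyl]-3-oxopropanoate | COC(=O)CC(=O)c1cc(OC)c(OCc2ccccc2)c(OC)c1 | intermediate
4 | methyl 3-[4-(benzyloxy)-3,5-dimethoxyphenyl]-2-diazo-3-oxopropanoate | COC(=O)C(=[N+]=[N-])C(=O)c1cc(OC)c(OCc2ccccc2)c(OC)c1 | intermediate
5 | methyl 3-(4-hydroxy-3-methoxyphenyl)propanoate (methyl dihydroferulate) | COC(=O)CCc1ccc(O)c(OC)c1 | starting material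
6 | methyl 3-[4-(benzyloxy)-3,5-dimethoxyphenyl]-2-[2-methoxy-4-(3-methoxy-3-oxopropyl)phenoxy]-3-oxopropanoate (racemic) | COC(=O)CCc1ccc(OC(C(=O)OC)C(=O)c2cc(OC)c(OCc3ccccc3)c(OC)c2)c(OC)c1 | intermediate
7 | methyl (E)-3-[4-(benzyloxy)-3,5-dimethoxyphenyl]-3-hydroxy-2-[2-methoxy-4-(3-methoxy-3-oxopropyl)phenoxy]prop-2-enoate (chelated enol of 6) | COC(=O)CCc1ccc(O/C(C(=O)OC)=C(/O)c2cc(OC)c(OCc3ccccc3)c(OC)c2)c(OC)c1 | intermediate
8 | methyl (2S,3R)-3-[4-(benzyloxy)-3,5-dimethoxyphenyl]-3-hydroxy-2-[2-methoxy-4-(3-methoxy-3-oxopropyl)phenoxy]propanoate | COC(=O)CCc1ccc(O[C@H](C(=O)OC)[C@H](O)c2cc(OC)c(OCc3ccccc3)c(OC)c2)c(OC)c1 | intermediate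
9 | (1R,2R)-1-[4-(benzyloxy)-3,5-dimethoxyphenyl]-2-[4-(3-hydroxypropyl)-2-methoxyphenoxy]propane-1,3-diol | COc1cc(CCCO)ccc1O[C@H](CO)[C@H](O)c1cc(OC)c(OCc2ccccc2)c(OC)c1 | intermediate
10 | (1R,2R)-1-(4-hydroxy-3,5-dimethoxyphenyl)-2-[4-(3-hydroxypropyl)-2-methoxyphenoxy]propane-1,3-diol | COc1cc(CCCO)ccc1O[C@H](CO)[C@H](O)c1cc(OC)c(O)c(OC)c1 | intermediate
11 | (2R)-3-hydroxy-1-(4-hydroxy-3,5-dimethoxyphenyl)-2-[4-(3-hydroxypropyl)-2-methoxyphenoxy]propan-1-one | COc1cc(CCCO)ccc1O[C@H](CO)C(=O)c1cc(OC)c(O)c(OC)c1 | target

## Step count and risk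

Total step count: 8. Longest linear sequence: 8 steps (1 to 11); 5 enters at step 4.

**Step 5 (key step).** The most likely failure is insufficient syn/anti control, or racemisation of C8 lagging behind reduction of the mismatched enantiomer. Either would surface as erosion of enantiopurity at C8 once C7 is oxidised, because the aryloxy group is larger and less basic than the alkoxy groups for which the syn preference is established. The fallback replaces catalyst control by auxiliary control. It sets out from 5 and comes back at 9.
- Phenol 5 is O-alkylated with commercial (S)-4-benzyl-3-(chloroacetyl)oxazolidin-2-one (K2CO3, NaI cat., acetone) to give (S)-4-benzyl-3-{2-[2-methoxy-4-(3-methoxy-3-oxopropyl)phenoxy]acetyl}oxazolidin-2-one F1.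
- Its dibutylboron Z-enolate (Bu2BOTf, iPr2NEt, CH2Cl2, −78 to 0 °C) adds to commercial 4-(benzyloxy)-3,5-dimethoxybenzaldehyde in an Evans syn-glycolate aldol reaction. This should give (S)-4-benzyl-3-[(2S,3R)-3-[4-(benzyloxy)-3,5-dimethoxyphenyl]-3-hydroxy-2-[2-methoxy-4-(3-methoxy-3-oxopropyl)phenoxy]propanoyl]oxazolidin-2-one F2, with both centres set by the auxiliary through the chair transition state.
- LiBH4 in THF then removes the auxiliary reductively and reduces the chain ester in the same operation, giving 9.

**Step 8.** The most likely failure is loss of chemoselectivity: oxidation of the electron-rich free phenol of ring A beyond the ketone stage, hydride abstraction at the benzylic C7′ methylene of ring B, or acid-promoted dehydration across C8–C9 by the hydroquinone formed. The fallback enforces selectivity with protecting groups. It sets out from 9 and comes back at 11.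
- The two primary hydroxyls are silylated selectively (TBSCl, imidazole, DMF, 0 °C) to give (1R,2R)-1-[4-(benzyloxy)-3,5-dimethoxyphenyl]-3-[(tert-butyldimethylsilyl)oxy]-2-{4-[3-((tert-butyldimethylsilyl)oxy)propyl]-2-methoxyphenoxy}propan-1-ol F3.
- Dess–Martin periodinane buffered with NaHCO3 oxidises the remaining C7 carbinol to (2R)-1-[4-(benzyloxy)-3,5-dimethoxyphenyl]-3-[(tert-butyldimethylsilyl)oxy]-2-{4-[3-((tert-butyldimethylsilyl)oxy)propyl]-2-methoxyphenoxy}propan-1-one F4.
- Hydrogenolysis (H2, Pd/C, EtOAc) gives (2R)-3-[(tert-butyldimethylsilyl)oxy]-2-{4-[3-((tert-butyldimethylsilyl)oxy)propyl]-2-methoxyphenoxy}-1-(4-hydroxy-3,5-dimethoxyphenyl)propan-1-one F5.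
- HF·pyridine in THF, a non-basic desilylation, releases 11.

**Step 4.** The most likely failure is diversion of the electrophilic carbenoid into attack on the electron-rich ring B of 5 (cyclopropanation and ring expansion, or aromatic C–H insertion), or into carbene dimerisation, instead of O–H insertion. The fallback forms the same C8–O4′ bond by ionic displacement. It sets out from 3 and comes back at 6.
- Chlorination of 3 (N-chlorosuccinimide, Mg(ClO4)2 cat., MeCN, rt) gives methyl 3-[4-(benzyloxy)-3,5-dimethoxyphenyl]-2-chloro-3-oxopropanoate F6.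
- The phenoxide of 5 (K2CO3, acetone, 50 °C) displaces the chloride to give 6.

**Step 7.** The most likely failure is hydrogenolytic loss of the benzylic C7 hydroxyl once the para-phenol is liberated, through quinone-methide-type activation on the catalyst surface. The fallback changes the order of events so that no benzylic carbinol is present during hydrogenolysis. It sets out from 9 and comes back at 11.
- Activated MnO2 in CH2Cl2 at rt oxidises the benzylic C7 carbinol selectively beside the two saturated primary alcohols, to give (2R)-1-[4-(benzyloxy)-3,5-dimethoxyphenyl]-3-hydroxy-2-[4-(3-hydroxypropyl)-2-methoxyphenoxy]propan-1-one F7.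
- Hydrogenolysis of the benzyl ether (H2, Pd/C, EtOAc, rt, stopped at one equivalent of uptake) gives 11.

## Further compounds

F1 | step 5 | (S)-4-benzyl-3-{2-[2-methoxy-4-(3-methoxy-3-oxopropyl)phenoxy]acetyl}oxazolidin-2-one | COC(=O)CCc1ccc(OCC(=O)N2[C@@H](Cc3ccccc3)COC2=O)c(OC)c1
F2 | step 5 | (S)-4-benzyl-3-[(2S,3R)-3-[4-(benzyloxy)-3,5-dimethoxyphenyl]-3-hydroxy-2-[2-methoxy-4-(3-methoxy-3-oxopropyl)phenoxy]propanoyl]oxazolidin-2-one | COC(=O)CCc1ccc(O[C@H](C(=O)N2[C@@H](Cc3ccccc3)COC2=O)[C@H](O)c2cc(OC)c(OCc3ccccc3)c(OC)c2)c(OC)c1
F3 | step 8 | (1R,2R)-1-[4-(benzyloxy)-3,5-dimethoxyphenyl]-3-[(tert-butyldimethylsilyl)oxy]-2-{4-[3-((tert-butyldimethylsilyl)oxy)propyl]-2-methoxyphenoxy}propan-1-ol | COc1cc(CCCO[Si](C)(C)C(C)(C)C)ccc1O[C@H](CO[Si](C)(C)C(C)(C)C)[C@H](O)c1cc(OC)c(OCc2ccccc2)c(OC)c1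
F4 | step 8 | (2R)-1-[4-(benzyloxy)-3,5-dimethoxyphenyl]-3-[(tert-butyldimethylsilyl)oxy]-2-{4-[3-((tert-butyldimethylsilyl)oxy)propyl]-2-methoxyphenoxy}propan-1-one | COc1cc(CCCO[Si](C)(C)C(C)(C)C)ccc1O[C@H](CO[Si](C)(C)C(C)(C)C)C(=O)c1cc(OC)c(OCc2ccccc2)c(OC)c1
F5 | step 8 | (2R)-3-[(tert-butyldimethylsilyl)oxy]-2-{4-[3-((tert-butyldimethylsilyl)oxy)propyl]-2-methoxyphenoxy}-1-(4-hydroxy-3,5-dimethoxyphenyl)propan-1-one | COc1cc(CCCO[Si](C)(C)C(C)(C)C)ccc1O[C@H](CO[Si](C)(C)C(C)(C)C)C(=O)c1cc(OC)c(O)c(OC)c1
F6 | step 4 | methyl 3-[4-(benzyloxy)-3,5-dimethoxyphenyl]-2-chloro-3-oxopropanoate (racemic) | COC(=O)C(Cl)C(=O)c1cc(OC)c(OCc2ccccc2)c(OC)c1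
F7 | step 7 | (2R)-1-[4-(benzyloxy)-3,5-dimethoxyphenyl]-3-hydroxy-2-[4-(3-hydroxypropyl)-2-methoxyphenoxy]propan-1-one | COc1cc(CCCO)ccc1O[C@H](CO)C(=O)c1cc(OC)c(OCc2ccccc2)c(OC)c1
A1 | alternative 1 | 1-[4-(benzyloxy)-3,5-dimethoxyphenyl]-2-bromoethan-1-one | BrCC(=O)c1cc(OC)c(OCc2ccccc2)c(OC)c1
A2 | alternative 1 | 4-(3-hydroxypropyl)-2-methoxyphenol (dihydroconiferyl alcohol) | COc1cc(CCCO)ccc1O
A3 | alternative 1 | 1-[4-(benzyloxy)-3,5-dimethoxyphenyl]-2-[4-(3-hydroxypropyl)-2-methoxyphenoxy]ethan-1-one | COc1cc(CCCO)ccc1OCC(=O)c1cc(OC)c(OCc2ccccc2)c(OC)c1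
A4 | alternative 1 | 1-[4-(benzyloxy)-3,5-dimethoxyphenyl]-3-hydroxy-2-[4-(3-hydroxypropyl)-2-methoxyphenoxy]propan-1-one (racemic) | COc1cc(CCCO)ccc1OC(CO)C(=O)c1cc(OC)c(OCc2ccccc2)c(OC)c1
A5 | alternative 2 | methyl (S)-2-hydroxy-3-(trityloxy)propanoate | COC(=O)[C@@H](O)COC(c1ccccc1)(c1ccccc1)c1ccccc1
A6 | alternative 2 | 4-{3-[(tert-butyldimethylsilyl)oxy]propyl}-2-methoxyphenol | COc1cc(CCCO[Si](C)(C)C(C)(C)C)ccc1O
A7 | alternative 2 | methyl (R)-2-{4-[3-((tert-butyldimethylsilyl)oxy)propyl]-2-methoxyphenoxy}-3-(trityloxy)propanoate | COC(=O)[C@@H](COC(c1ccccc1)(c1ccccc1)c1ccccc1)Oc1ccc(CCCO[Si](C)(C)C(C)(C)C)cc1OC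
A8 | alternative 2 | [4-(benzyloxy)-3,5-dimethoxyphenyl]lithium | [Li]c1cc(OC)c(OCc2ccccc2)c(OC)c1
A9 | alternative 3 | (E)-4-(3-hydroxyprop-1-en-1-yl)-2,6-dimethoxyphenol (sinapyl alcohol) | COc1cc(/C=C/CO)cc(OC)c1O
A10 | alternative 3 | 4-{3-hydroxy-2-[4-(3-hydroxypropyl)-2-methoxyphenoxy]propylidene}-2,6-dimethoxycyclohexa-2,5-dien-1-one (quinone methide, racemic) | COC1=CC(=CC(CO)Oc2ccc(CCCO)cc2OC)C=C(OC)C1=O
A11 | alternative 3 | 1-(4-hydroxy-3,5-dimethoxyphenyl)-2-[4-(3-hydroxypropyl)-2-methoxyphenoxy]propane-1,3-diol (mixture of four stereoisomers) | COc1cc(CCCO)ccc1OC(CO)C(O)c1cc(OC)c(O)c(OC)c1
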